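# Proposed total synthesis of CNP0211965.1 by an intramolecular photochemical Danheiser benzannulation

Abbreviations used in names: DBP = 3,4-bis(benzyloxy)phenyl; HBE = hexa-O-benzyl-epigallocatechin-8-yl, i.e. (2R,3R)-3,5,7-tris(benzyloxy)-2-[3,4,5-tris(benzyloxy)phenyl]chroman-8-yl. Flavan numbering is used for both halves ("upper" = the 7-hydroxyflavan, "lower" = the epigallocatechin unit), also for open-chain intermediates.

Numbering: 1 (−)-epigallocatechin; 3 its hexabenzyl ether; 5 the 8-aldehyde; 11 the glutaric anhydride; 12 the hemiester; 16 the vinyl lactone; 21 the (S)-carbinol; 24 the ynol ether; 26 the vinyl ketone; 28 the diazo ketone (precursor of the key step); 33 the product of the key step; 34 the target. Further starting materials are 6, 17 and 22. All numbers 1–34 are defined in the steps and the compound list.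

Assumption 1: the target is read as (2S,4R) in the upper flavan (2-aryl and 4-aryl trans) and (2R,3R) in the lower unit, which is the configuration of (−)-epigallocatechin.

Assumption 2: the quinidine-derived catalyst of step 9 is taken to give the (3S)-acid 12; if the first run shows the opposite sense, its quinine-derived pseudoenantiomer is used and nothing else changes.

## Analysis of the target

The molecule is a 4→8 linked biflavanoid: an upper 3-deoxyflavan (rings A and C, catechol ring B) is bonded through its C4 to C8 of a lower (−)-epigallocatechin unit. There are four stereocentres in two unconnected pairs: lower C2/C3 (R,R, cis) and upper C2 (S)/C4 (R), whose aryl groups are trans on upper ring C. The lower pair comes with epigallocatechin; the upper pair is 1,3-related across a CH2 group and has to be set by reagents, since the resident centres are too remote to help. Eight phenols and the secondary 3-OH need global protection, and the C4–C8 bond and the benzylic C2–O bonds rule out strong acid. The hard point is upper C4, a methine bearing the 2,6-dioxygenated lower C8, which is difficult to reach by stereocontrolled arylation once upper ring A exists. The plan rests on the substitution of upper ring A: only C7 (OH), C8a (O1) and C4a (C4) carry substituents, while C5, C6 and C8 are CH. This is the pattern of a phenol assembled from a vinylketene (C4a, C5, C6, C7 and the C7 oxygen) and a terminal alkoxyacetylene (C8, C8a, O1). Upper rings A and C can therefore be closed together, late, from an open chain in which C2 and C4 are already fixed.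

## Retrosynthetic reasoning

**34 ⇒ 33.** The eight benzyl–oxygen bonds are cut last. Benzyl ethers come off in one neutral hydrogenolysis and withstand hydride reagents, organolithium reagents, strong bases, fluoride and long-wavelength light. The upper 7-OH needs no protecting group, because it is created in the preceding step.

**33 ⇒ 28.** Four bonds of upper ring A are cut: C4a–C5, C7–C8, C8a–C4a and C6–C7. This leaves a vinyl group (C5, C6), a ketone carbon (C7), a diazo carbon (C4a) and an ethynyl ether (C8, C8a, O1) on one chain that already holds C2, C3 and C4. The cut is made here because no other disconnection of ring A uses the absence of substituents at C5, C6 and C8 and forms ring C in the same event. It also avoids any electrophilic substitution on the upper ring and any arylation at C4. The forward reaction must turn the diazo ketone into a vinylketene, add it to the tethered ynol ether in the fused sense, and carry the adduct through ring opening and 6π closure to the phenol without touching C2 or C4.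

**28 ⇒ 26 ⇒ 25 ⇒ 24.** The diazo group is disconnected from the one enolisable position of vinyl ketone 26. The ketone is taken back to allylic alcohol 25 and its silyl ether 24, because the ynol ether has to be made under strongly basic, organometallic conditions. A ketone or an ester would not survive these, and a δ-hydroxy ester would lactonise under them. The vinyl ketone is therefore carried as a protected carbinol and unmasked only after the ynol ether is in place, which leaves three mild steps between the ynol ether and the key step.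

**24 ⇒ 21 + 22.** The O1–C8a bond is cut between the carbinol oxygen of 21 and a two-carbon unit from 22. The oxygen that becomes O1 is already on C2, so forming the ynol ether cannot affect the C2 configuration.

**21 ⇒ 20 ⇒ 19 ⇒ 16 + 17.** The C2–H bond is disconnected (catalyst-controlled ketone reduction sets upper C2). Then the aryl–carbonyl bond is cut, giving lactone 16 and the aryl nucleophile from 17. A lactone is preferred to an open ester because it accepts exactly one organolithium and releases the allylic hydroxyl for silylation at the same time.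

**16 ⇒ 14 ⇒ 12.** The vinyl–carbinol bond is cut back to aldehyde 14, which comes from the acid arm of hemiester 12 by selective reduction. The ester arm of 12 is kept for the lactone.

**12 ⇒ 11.** Upper C4 is traced to the prochiral anhydride 11. Its two carbonyl groups are differentiated by a catalyst at a site remote from the bulky aryl group, so the 2,6-disubstituted aryl residue is only a bystander in the stereodetermining step.

**11 ⇒ 10 ⇒ 9 ⇒ 8 ⇒ 5 + 6.** The two C4–CH2 bonds go back to the aldehyde carbon of 5 and two molecules of 6 (condensation with the first, conjugate addition of the second, loss of two ester groups, hydrolysis, cyclodehydration).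

**5 ⇒ 4 ⇒ 3 ⇒ 2 ⇒ 1.** The formyl carbon is cut from lower C8, which is addressed through bromide 4. The benzyl ethers are taken off in two stages back to 1, which supplies both lower stereocentres and all lower ring atoms.

## Alternatives that were turned down

Alternative 1: The lower phloroglucinol ring is disconnected instead.
- Forward key step: thermal Danheiser benzannulation of cyclobutenone A2 with the flavan-4-yl siloxyalkyne A3 gives phenol A1, forming lower C7–C8, C8a–C4a and C6–C7.
- For: the intermolecular thermal reaction of a cyclobutenone with a siloxyalkyne is the best-established form of this benzannulation. On precedent it is stronger than the intramolecular photochemical variant chosen here. It also delivers the three ring oxygens already differentiated (free OH, silyl ether, benzyl ether).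
- Against: it discards 1. The lower pyran ring and its cis C2/C3 pair must then be built from the cinnamyl chain of A1 (asymmetric oxidation of the alkene, cyclisation onto the C8a oxygen). The 2,3-cis series is the less direct outcome of such cyclisations and needs a correction at C3. A3 carries the upper C4 centre at a propargylic, benzylic position that must survive prolonged heating. At least six further steps follow the key step.
- Comparison: the chosen route takes two stereocentres and the whole lower skeleton from the chiral pool and builds the simpler ring, at the price of a less precedented ring-forming step.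

Alternative 2: Upper O1–C2 is disconnected.
- Forward key step: the phenol of the 1,3,3-triarylpropan-1-ol A5 displaces the activated (R)-carbinol under Mitsunobu conditions with inversion, closing upper ring C to the nona-O-benzyl compound A4.
- For: this is the most conservative ring closure of the four strategies, and A4 is one hydrogenolysis from 34. On predictability of the ring-forming step it is clearly stronger than the chosen route, and it needs neither a ynol ether nor a diazo compound.
- Against: the difficulty moves into A5. Its C4 is a diaryl-substituted methine flanked by two ortho-oxygenated, electron-rich rings, one of them the 2,6-disubstituted lower C8. Such a centre is hard to set by catalytic arylation and is prone to ionisation. The electron-rich benzylic carbinol can also ionise or eliminate under the activation, which would erode the inversion.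
- Comparison: in the chosen route C4 is set on an aliphatic anhydride before upper ring A exists. That is what the benzannulation offers in place of the safer ring closure.

Alternative 3: Lower O1–C2 and C3–C4 are disconnected.
- Forward key step: a secondary-amine catalyst joins salicylaldehyde A7 and cinnamaldehyde A8 by oxa-Michael addition and aldol condensation to the 2H-chromene-3-carbaldehyde A6, with lower C2 set by the catalyst.
- For: the union is catalytic, asymmetric and convergent, and the reaction type is known for simple salicylaldehydes and enals. On convergence it is at least as good as the chosen route.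
- Against: in A7 the phenol is flanked by the bulky flavan-4-yl group and the aldehyde is deactivated by two para/ortho oxygens, so both bond-forming events are slowed. The catalyst has to override two resident stereocentres. A6 is at the wrong oxidation pattern: the formyl group must be removed and a cis 3-hydroxyl installed, most plausibly by passing C3 through the ketone oxidation level, at which C2 is benzylic and α to the carbonyl, hence epimerisable. A7 also presupposes the upper flavan and the C4–C8 bond, so the main problem stays unsolved.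
- Comparison: the chosen route keeps 1 intact and spends its steps on the two upper stereocentres only.

Key step: step 19

## Route

Step 1
Reactants: 1 (−)-epigallocatechin
Product: 2 5,7,3′,4′,5′-penta-O-benzyl-(−)-epigallocatechin (3-OH free)
Conditions: BnBr (5.5 equiv), K2CO3, DMF, N2, 0 °C → rt
Reagents that add atoms: benzyl bromide, BrCc1ccccc1
Why: Williamson ether synthesis; carbonate deprotonates only the five phenols, so the secondary 3-OH stays free, and exclusion of air at low temperature keeps the phenolates from oxidising and C2 from epimerising through ring opening.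

Step 2
Reactants: 2 5,7,3′,4′,5′-penta-O-benzyl-(−)-epigallocatechin
Product: 3 3,5,7,3′,4′,5′-hexa-O-benzyl-(−)-epigallocatechin
Conditions: NaH, BnBr, Bu4NI (cat.), DMF, 0 °C → rt
Reagents that add atoms: benzyl bromide, BrCc1ccccc1
Why: Williamson ether synthesis on the secondary alkoxide; with all phenols capped there is no path for base-induced opening of the pyran ring, and the molecule now carries a single kind of protecting group.

Step 3
Reactants: 3 3,5,7,3′,4′,5′-hexa-O-benzyl-(−)-epigallocatechin
Product: 4 8-bromo-hexa-O-benzyl-(−)-epigallocatechin (HBE–Br)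
Conditions: NBS (1.0 equiv), CH2Cl2, −78 → 0 °C
Reagents that add atoms: N-bromosuccinimide, O=C1CCC(=O)N1Br
Why: Electrophilic aromatic bromination; the phloroglucinol-type ring A is far more nucleophilic than the tris(benzyloxy)phenyl ring, and C8 (between one benzyloxy group and the ring oxygen) is attacked in preference to C6 (between two benzyloxy groups), the usual preference of 5,7-di-O-benzylflavan-3-ol ethers.

Step 4
Reactants: 4 8-bromo-hexa-O-benzyl-(−)-epigallocatechin
Product: 5 hexa-O-benzyl-(−)-epigallocatechin-8-carbaldehyde (HBE–CHO)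
Conditions: n-BuLi (1.1 equiv), THF, −78 °C; DMF, −78 → 0 °C; aq. NH4Cl
Reagents that add atoms: N,N-dimethylformamide, CN(C)C=O
Why: Bromine–lithium exchange at −78 °C outruns deprotonation at the benzylic ether positions; the aryllithium is formylated by DMF (Bouveault aldehyde synthesis) and the aldehyde is released only on aqueous work-up.

Step 5
Reactants: 5 hexa-O-benzyl-(−)-epigallocatechin-8-carbaldehyde; 6 diethyl malonate
Product: 8 tetraethyl 2-(HBE)propane-1,1,3,3-tetracarboxylate, via arylidenemalonate 7 (not isolated)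
Conditions: 6 (1.2 equiv), piperidine (cat.), AcOH (cat.), toluene, reflux, Dean–Stark; concentrate; then 6 (2 equiv), NaOEt (0.3 equiv), EtOH–THF, 40 °C; AcOH quench
Reagents that add atoms: diethyl malonate (second molecule of 6; the Michael donor), CCOC(=O)CC(=O)OCC
Why: Knoevenagel condensation of 5 with one molecule of 6 (water removed azeotropically) followed by Michael addition of a second molecule of 6 to 7, so that 8 holds both malonate units; the two ortho substituents twist the aryl ring out of conjugation with the alkene, which keeps it electrophilic, and excess 6 with a mildly acidic quench holds the adduct against retro-Michael loss. The new benzylic carbon bears two identical arms and is not yet a stereocentre.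

Step 6
Reactants: 8 tetraethyl 2-(HBE)propane-1,1,3,3-tetracarboxylate
Product: 9 diethyl 3-(HBE)pentanedioate
Conditions: LiCl, H2O, DMSO, 140 °C
Reagents that add atoms: none
Why: Krapcho dealkoxycarbonylation; chloride dealkylates one ester of each malonate and the carboxylate loses CO2 under neutral conditions, so the benzyl ethers are untouched and the retro-Michael reaction that threatens under hydroxide is avoided.

Step 7
Reactants: 9 diethyl 3-(HBE)pentanedioate
Product: 10 3-(HBE)pentanedioic acid
Conditions: LiOH, THF–MeOH–H2O, 40 °C; then 1 M HCl, 0 °C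
Reagents that add atoms: lithium hydroxide (its oxygen ends in the two carboxyl groups), [Li+].[OH-]
Why: Saponification of two unhindered ethyl esters; the diacid is set free with cold dilute acid, which aryl benzyl ethers tolerate.

Step 8
Reactants: 10 3-(HBE)pentanedioic acid
Product: 11 4-(HBE)oxane-2,6-dione (3-arylglutaric anhydride)
Conditions: Ac2O, 60 °C; evaporate with toluene
Reagents that add atoms: none
Why: Cyclodehydration of a glutaric acid to the six-membered anhydride through the mixed anhydride; the product is prochiral at the aryl-bearing carbon, its two carbonyl groups differing only through the remote chirality of HBE.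

Step 9
Reactants: 11 4-(HBE)oxane-2,6-dione
Product: 12 (3S)-5-methoxy-5-oxo-3-(HBE)pentanoic acid
Conditions: MeOH (10 equiv), quinidine-derived 3,5-bis(trifluoromethyl)benzenesulfonamide organocatalyst (10 mol %), MTBE, −20 °C → rt
Reagents that add atoms: methanol, CO
Why: Catalytic desymmetrising alcoholysis of a 3-arylglutaric anhydride; the bifunctional cinchona catalyst activates methanol with its quinuclidine nitrogen and one carbonyl with the sulfonamide N–H, so upper C4 is set by the catalyst. Because HBE is chiral the two possible hemiesters are diastereomers, and the minor one can be removed by chromatography or as a crystalline amine salt. The acid arm becomes the vinyl ketone side (future C4a), the ester arm the carbinol side (future C3 and C2).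

Step 10
Reactants: 12 (3S)-5-methoxy-5-oxo-3-(HBE)pentanoic acid
Product: 14 methyl (3S)-5-oxo-3-(HBE)pentanoate, via acid chloride 13 (not isolated)
Conditions: 1-chloro-N,N,2-trimethylprop-1-en-1-amine (1.05 equiv), CH2Cl2, 0 °C; evaporate below 20 °C; LiAlH(Ot-Bu)3 (1.05 equiv), THF, −78 °C
Reagents that add atoms: none
Why: The acid chloride is formed under neutral conditions (no HCl, no formylating species that could attack the electron-rich ring) and reduced by the hindered hydride, which at −78 °C stops at the aldehyde and spares the methyl ester (acid chloride to aldehyde reduction). The chloride is kept cold so that it cannot close back to the symmetrical anhydride, which would erase C4.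

Step 11
Reactants: 14 methyl (3S)-5-oxo-3-(HBE)pentanoate
Product: 16 (4S)-4-(HBE)-6-vinyloxan-2-one (both C6 epimers), via hydroxy ester 15 (not isolated)
Conditions: CH2=CHMgBr (1.2 equiv), THF, −78 °C; aq. NH4Cl; then PPTS (cat.), toluene, 50 °C
Reagents that add atoms: vinylmagnesium bromide, C=C[Mg]Br
Why: Grignard addition to the aldehyde, which is far more reactive than the ester at −78 °C, then acid-catalysed lactonisation of the δ-hydroxy ester. The new carbinol centre is formed without control and needs none, since it is oxidised in step 17; the lactone ties up the hydroxyl and provides a carbonyl that accepts one organolithium only.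

Step 12
Reactants: 16 (4S)-4-(HBE)-6-vinyloxan-2-one; 17 4-bromo-1,2-bis(benzyloxy)benzene
Product: 19 (3S)-1-(DBP)-5-hydroxy-3-(HBE)hept-6-en-1-one (both C5 epimers), via aryllithium 18 (not isolated)
Conditions: 17 (1.1 equiv), n-BuLi (1.05 equiv), THF, −78 °C; add to 16, THF, −78 °C; aq. NH4Cl at −78 °C
Reagents that add atoms: none
Why: Addition of an aryllithium to a δ-lactone; the lithium hemiketal alkoxide formed at −78 °C does not collapse before protonation, so only one aryl group enters and the aryl ketone and the allylic alcohol appear together on work-up.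

Step 13
Reactants: 19 (3S)-1-(DBP)-5-hydroxy-3-(HBE)hept-6-en-1-one
Product: 20 (3S)-1-(DBP)-3-(HBE)-5-(triethylsilyloxy)hept-6-en-1-one (both C5 epimers)
Conditions: Et3SiCl, imidazole, DMF, 0 °C
Reagents that add atoms: chlorotriethylsilane, CC[Si](CC)(CC)Cl
Why: Silylation of the secondary allylic alcohol; the silyl ether is the masked form of the vinyl ketone, it survives borane reagents, KH and n-BuLi where a ketone or ester would not, and fluoride removes it under conditions a ynol ether tolerates.

Step 14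
Reactants: 20 (3S)-1-(DBP)-3-(HBE)-5-(triethylsilyloxy)hept-6-en-1-one
Product: 21 (1S,3R)-1-(DBP)-3-(HBE)-5-(triethylsilyloxy)hept-6-en-1-ol (both C5 epimers)
Conditions: (R)-Me-CBS oxazaborolidine (0.3 equiv), catecholborane (2 equiv), toluene, −78 → −40 °C; MeOH; aq. NaOH wash
Reagents that add atoms: none
Why: Corey–Bakshi–Shibata reduction; the ketone binds to the catalyst with the aryl group as the large substituent, and the (R)-catalyst should deliver hydride to give the (S)-carbinol (upper C2) by catalyst control, as for aryl alkyl ketones in general. Catecholborane is the hydride source because it does not hydroborate the terminal alkene at low temperature.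

Step 15
Reactants: 21 (1S,3R)-1-(DBP)-3-(HBE)-5-(triethylsilyloxy)hept-6-en-1-ol; 22 trichloroethylene
Product: 24 (5R,7S)-7-(DBP)-7-(ethynyloxy)-5-(HBE)-3-(triethylsilyloxy)hept-1-ene (both C3 epimers), via dichlorovinyl ether 23 (not isolated)
Conditions: KH (2.2 equiv), THF, 0 °C → rt; 22 (1.2 equiv), rt; then n-BuLi (2.6 equiv), −78 → −40 °C; MeOH, −78 °C; cold pH 7 buffer
Reagents that add atoms: none
Why: Alkoxide/trichloroethylene route to ynol ethers; the potassium alkoxide adds to dichloroacetylene formed in situ from 22 to give the (E)-1,2-dichlorovinyl ether, and n-BuLi then eliminates HCl and exchanges the remaining chlorine to the lithium alkynyl ether, which methanol protonates. The carbinol C–O bond is not touched, so upper C2 keeps its configuration, and the neutral cold work-up avoids acid-catalysed hydration of the ynol ether.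

Step 16
Reactants: 24 (5R,7S)-7-(DBP)-7-(ethynyloxy)-5-(HBE)-3-(triethylsilyloxy)hept-1-ene
Product: 25 (5S,7S)-7-(DBP)-7-(ethynyloxy)-5-(HBE)hept-1-en-3-ol (both C3 epimers)
Conditions: Bu4NF (1.1 equiv), THF, 0 °C; pH 7 buffer
Reagents that add atoms: none
Why: Fluoride cleavage of the triethylsilyl ether at 0 °C; the base-stable ynol ether and the benzyl ethers are not affected.

Step 17
Reactants: 25 (5S,7S)-7-(DBP)-7-(ethynyloxy)-5-(HBE)hept-1-en-3-ol
Product: 26 (5R,7S)-7-(DBP)-7-(ethynyloxy)-5-(HBE)hept-1-en-3-one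
Conditions: Dess–Martin periodinane (1.3 equiv), NaHCO3, CH2Cl2, 0 °C
Reagents that add atoms: none
Why: Dess–Martin oxidation of the allylic alcohol to the vinyl ketone under bicarbonate buffer, so that no acetic acid reaches the ynol ether; the two carbinol epimers converge to one ketone.

Step 18
Reactants: 26 (5R,7S)-7-(DBP)-7-(ethynyloxy)-5-(HBE)hept-1-en-3-one
Product: 28 (5S,7S)-4-diazo-7-(DBP)-7-(ethynyloxy)-5-(HBE)hept-1-en-3-one, via trifluoroacetyl ketone 27 (not isolated)
Conditions: 26 added slowly to LiN(SiMe3)2 (1.1 equiv), THF, −78 °C; CF3CO2CH2CF3 (1.3 equiv), −78 °C; then MsN3 (1.5 equiv), Et3N (1.5 equiv), H2O (1 equiv), MeCN, 0 → 15 °C, dark; no acidic work-up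
Reagents that add atoms: methanesulfonyl azide, CS(=O)(=O)N=[N+]=[N-]
Why: Detrifluoroacetylative diazo transfer, the standard entry to α′-diazo enones; the ketone has a single enolisable position (the future C4a), its lithium enolate is C-acylated by the trifluoroacetate ester, and the 1,3-diketone takes the diazo group from MsN3 with loss of the trifluoroacetyl group. Slow addition of 26 to the base keeps free enone away from the enolate, and C4, which is β to the carbonyl, cannot epimerise.

Step 19
Reactants: 28 (5S,7S)-4-diazo-7-(DBP)-7-(ethynyloxy)-5-(HBE)hept-1-en-3-one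
Product: 33 (2S,4R)-2-(DBP)-4-(HBE)chroman-7-ol (octa-O-benzyl ether of the target; upper 7-OH free), via vinylketene 29 (not isolated), via fused vinylcyclobutenone 30 (not isolated), via dienylketene 31 (not isolated), via cyclohexadienone 32 (not isolated)
Conditions: hν (365 nm LEDs, Pyrex), degassed toluene, 0.003 M, 10–15 °C until the diazo band has gone; then 80 °C, dark, 2 h
Reagents that add atoms: none
Why: Proposed new method: light expels N2 and the vinyl group migrates from the carbonyl carbon to the diazo carbon (Wolff rearrangement), giving vinylketene 29, whose α-carbon is the future C4a and whose carbonyl carbon is the future C7. The ketene adds [2+2] to the tethered ynol ether, the terminal alkyne carbon bonding to the ketene carbonyl carbon (C7–C8) and the oxygen-bearing carbon to the ketene α-carbon (C8a–C4a); this cycloaddition closes ring C as the six-membered ring of the bicyclo[4.2.0] ketone 30. Conrotatory 4π opening of 30 gives dienylketene 31, in which the C4a=C8a double bond lies inside ring C, so the vinyl and ketenyl groups are necessarily cis; 6π electrocyclisation (C6–C7) and enolisation of 32 then close ring A as the phenol. The closest known reaction type is the intermolecular photochemical Danheiser benzannulation of α-diazo enones with alkoxy- and siloxyalkynes; an intramolecular version with an oxygen-tethered terminal ynol ether has not been shown. No stereocentre is created in 33: C2 and C4 are carried in from 28 and the transient quaternary centre of 30 vanishes on ring opening. The regiochemistry of the [2+2] is fixed by the polarisation of the ynol ether and by the four-atom tether, since the reverse orientation would require a bridged ring. Light of 365 nm is absorbed by the diazo ketone only and not by the benzyl ethers, and high dilution keeps the ketene from dimerising or acylating product phenol. The irradiation is run below 20 °C so that the thermally labile benzylic ynol ether (retro-ene loss, sigmatropic shift) is consumed by the cycloaddition before the solution is warmed for the ring opening.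

Step 20
Reactants: 33 (2S,4R)-2-(DBP)-4-(HBE)chroman-7-ol
Product: 34 (2R,3R)-8-[(2S,4R)-2-(3,4-dihydroxyphenyl)-7-hydroxychroman-4-yl]-2-(3,4,5-trihydroxyphenyl)chromane-3,5,7-triol (CNP0211965.1)
Conditions: H2 (1 atm), Pd(OH)2 on carbon, THF–MeOH, rt
Reagents that add atoms: none
Why: Hydrogenolysis of the eight benzyl ethers in a neutral solvent; the ring C–O bonds and the C4–C8 bond are not cleaved under these conditions, as is usual for benzylated oligoflavanoids, and no stereocentre is at risk.

## Compound list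

1 | (−)-epigallocatechin | Oc1cc(O)c2c(c1)O[C@H](c1cc(O)c(O)c(O)c1)[C@H](O)C2 | starting material
2 | 5,7,3′,4′,5′-penta-O-benzyl-(−)-epigallocatechin | c1ccccc1COc1cc(OCc3ccccc3)c2c(c1)O[C@H](c1cc(OCc3ccccc3)c(OCc3ccccc3)c(OCc3ccccc3)c1)[C@H](O)C2 | intermediate
3 | 3,5,7,3′,4′,5′-hexa-O-benzyl-(−)-epigallocatechin | c1ccccc1COc1cc(OCc3ccccc3)c2c(c1)O[C@H](c1cc(OCc3ccccc3)c(OCc3ccccc3)c(OCc3ccccc3)c1)[C@H](OCc1ccccc1)C2 | intermediate
4 | 8-bromo-hexa-O-benzyl-(−)-epigallocatechin | Brc1c(OCc2ccccc2)cc(OCc2ccccc2)c2c1O[C@H](c1cc(OCc3ccccc3)c(OCc3ccccc3)c(OCc3ccccc3)c1)[C@H](OCc1ccccc1)C2 | intermediate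
5 | hexa-O-benzyl-(−)-epigallocatechin-8-carbaldehyde | O=Cc1c(OCc2ccccc2)cc(OCc2ccccc2)c2c1O[C@H](c1cc(OCc3ccccc3)c(OCc3ccccc3)c(OCc3ccccc3)c1)[C@H](OCc1ccccc1)C2 | intermediate
6 | diethyl malonate | CCOC(=O)CC(=O)OCC | starting material
7 | diethyl 2-(HBE-methylidene)malonate | CCOC(=O)C(C(=O)OCC)=Cc1c(OCc2ccccc2)cc(OCc2ccccc2)c2c1O[C@H](c1cc(OCc3ccccc3)c(OCc3ccccc3)c(OCc3ccccc3)c1)[C@H](OCc1ccccc1)C2 | intermediate
8 | tetraethyl 2-(HBE)propane-1,1,3,3-tetracarboxylate | CCOC(=O)C(C(=O)OCC)C(C(C(=O)OCC)C(=O)OCC)c1c(OCc2ccccc2)cc(OCc2ccccc2)c2c1O[C@H](c1cc(OCc3ccccc3)c(OCc3ccccc3)c(OCc3ccccc3)c1)[C@H](OCc1ccccc1)C2 | intermediate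
9 | diethyl 3-(HBE)pentanedioate | CCOC(=O)CC(CC(=O)OCC)c1c(OCc2ccccc2)cc(OCc2ccccc2)c2c1O[C@H](c1cc(OCc3ccccc3)c(OCc3ccccc3)c(OCc3ccccc3)c1)[C@H](OCc1ccccc1)C2 | intermediate
10 | 3-(HBE)pentanedioic acid | OC(=O)CC(CC(=O)O)c1c(OCc2ccccc2)cc(OCc2ccccc2)c2c1O[C@H](c1cc(OCc3ccccc3)c(OCc3ccccc3)c(OCc3ccccc3)c1)[C@H](OCc1ccccc1)C2 | intermediate
11 | 4-(HBE)oxane-2,6-dione | O=C1CC(CC(=O)O1)c1c(OCc2ccccc2)cc(OCc2ccccc2)c2c1O[C@H](c1cc(OCc3ccccc3)c(OCc3ccccc3)c(OCc3ccccc3)c1)[C@H](OCc1ccccc1)C2 | intermediate
12 | (3S)-5-methoxy-5-oxo-3-(HBE)pentanoic acid | COC(=O)C[C@H](CC(=O)O)c1c(OCc2ccccc2)cc(OCc2ccccc2)c2c1O[C@H](c1cc(OCc3ccccc3)c(OCc3ccccc3)c(OCc3ccccc3)c1)[C@H](OCc1ccccc1)C2 | intermediate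
13 | methyl (3R)-5-chloro-5-oxo-3-(HBE)pentanoate | COC(=O)C[C@H](CC(=O)Cl)c1c(OCc2ccccc2)cc(OCc2ccccc2)c2c1O[C@H](c1cc(OCc3ccccc3)c(OCc3ccccc3)c(OCc3ccccc3)c1)[C@H](OCc1ccccc1)C2 | intermediate
14 | methyl (3S)-5-oxo-3-(HBE)pentanoate | COC(=O)C[C@H](CC=O)c1c(OCc2ccccc2)cc(OCc2ccccc2)c2c1O[C@H](c1cc(OCc3ccccc3)c(OCc3ccccc3)c(OCc3ccccc3)c1)[C@H](OCc1ccccc1)C2 | intermediate
15 | methyl (3S)-5-hydroxy-3-(HBE)hept-6-enoate (both C5 epimers) | COC(=O)C[C@H](CC(O)C=C)c1c(OCc2ccccc2)cc(OCc2ccccc2)c2c1O[C@H](c1cc(OCc3ccccc3)c(OCc3ccccc3)c(OCc3ccccc3)c1)[C@H](OCc1ccccc1)C2 | intermediate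
16 | (4S)-4-(HBE)-6-vinyloxan-2-one (both C6 epimers) | C=CC1C[C@@H](CC(=O)O1)c1c(OCc2ccccc2)cc(OCc2ccccc2)c2c1O[C@H](c1cc(OCc3ccccc3)c(OCc3ccccc3)c(OCc3ccccc3)c1)[C@H](OCc1ccccc1)C2 | intermediate
17 | 4-bromo-1,2-bis(benzyloxy)benzene | Brc1ccc(OCc2ccccc2)c(OCc2ccccc2)c1 | starting material
18 | [3,4-bis(benzyloxy)phenyl]lithium | [Li]c1ccc(OCc2ccccc2)c(OCc2ccccc2)c1 | intermediate
19 | (3S)-1-(DBP)-5-hydroxy-3-(HBE)hept-6-en-1-one (both C5 epimers) | C=CC(O)C[C@@H](CC(=O)c1ccc(OCc2ccccc2)c(OCc2ccccc2)c1)c1c(OCc2ccccc2)cc(OCc2ccccc2)c2c1O[C@H](c1cc(OCc3ccccc3)c(OCc3ccccc3)c(OCc3ccccc3)c1)[C@H](OCc1ccccc1)C2 | intermediate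
20 | (3S)-1-(DBP)-3-(HBE)-5-(triethylsilyloxy)hept-6-en-1-one (both C5 epimers) | C=CC(O[Si](CC)(CC)CC)C[C@@H](CC(=O)c1ccc(OCc2ccccc2)c(OCc2ccccc2)c1)c1c(OCc2ccccc2)cc(OCc2ccccc2)c2c1O[C@H](c1cc(OCc3ccccc3)c(OCc3ccccc3)c(OCc3ccccc3)c1)[C@H](OCc1ccccc1)C2 | intermediate
21 | (1S,3R)-1-(DBP)-3-(HBE)-5-(triethylsilyloxy)hept-6-en-1-ol (both C5 epimers) | C=CC(O[Si](CC)(CC)CC)C[C@@H](C[C@H](O)c1ccc(OCc2ccccc2)c(OCc2ccccc2)c1)c1c(OCc2ccccc2)cc(OCc2ccccc2)c2c1O[C@H](c1cc(OCc3ccccc3)c(OCc3ccccc3)c(OCc3ccccc3)c1)[C@H](OCc1ccccc1)C2 | intermediate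
22 | trichloroethylene | ClC=C(Cl)Cl | starting material
23 | (E)-1,2-dichlorovinyl ether of 21 | C=CC(O[Si](CC)(CC)CC)C[C@@H](C[C@H](O/C(Cl)=C\Cl)c1ccc(OCc2ccccc2)c(OCc2ccccc2)c1)c1c(OCc2ccccc2)cc(OCc2ccccc2)c2c1O[C@H](c1cc(OCc3ccccc3)c(OCc3ccccc3)c(OCc3ccccc3)c1)[C@H](OCc1ccccc1)C2 | intermediate
24 | (5R,7S)-7-(DBP)-7-(ethynyloxy)-5-(HBE)-3-(triethylsilyloxy)hept-1-ene (both C3 epimers) | C=CC(O[Si](CC)(CC)CC)C[C@@H](C[C@H](OC#C)c1ccc(OCc2ccccc2)c(OCc2ccccc2)c1)c1c(OCc2ccccc2)cc(OCc2ccccc2)c2c1O[C@H](c1cc(OCc3ccccc3)c(OCc3ccccc3)c(OCc3ccccc3)c1)[C@H](OCc1ccccc1)C2 | intermediate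
25 | (5S,7S)-7-(DBP)-7-(ethynyloxy)-5-(HBE)hept-1-en-3-ol (both C3 epimers) | C=CC(O)C[C@@H](C[C@H](OC#C)c1ccc(OCc2ccccc2)c(OCc2ccccc2)c1)c1c(OCc2ccccc2)cc(OCc2ccccc2)c2c1O[C@H](c1cc(OCc3ccccc3)c(OCc3ccccc3)c(OCc3ccccc3)c1)[C@H](OCc1ccccc1)C2 | intermediate
26 | (5R,7S)-7-(DBP)-7-(ethynyloxy)-5-(HBE)hept-1-en-3-one | C=CC(=O)C[C@@H](C[C@H](OC#C)c1ccc(OCc2ccccc2)c(OCc2ccccc2)c1)c1c(OCc2ccccc2)cc(OCc2ccccc2)c2c1O[C@H](c1cc(OCc3ccccc3)c(OCc3ccccc3)c(OCc3ccccc3)c1)[C@H](OCc1ccccc1)C2 | intermediate
27 | 4-(trifluoroacetyl) derivative of 26 (C4 epimers and enol forms, C5 and C7 as in 26) | C=CC(=O)C(C(=O)C(F)(F)F)[C@@H](C[C@H](OC#C)c1ccc(OCc2ccccc2)c(OCc2ccccc2)c1)c1c(OCc2ccccc2)cc(OCc2ccccc2)c2c1O[C@H](c1cc(OCc3ccccc3)c(OCc3ccccc3)c(OCc3ccccc3)c1)[C@H](OCc1ccccc1)C2 | intermediate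
28 | (5S,7S)-4-diazo-7-(DBP)-7-(ethynyloxy)-5-(HBE)hept-1-en-3-one | C=CC(=O)C(=[N+]=[N-])[C@@H](C[C@H](OC#C)c1ccc(OCc2ccccc2)c(OCc2ccccc2)c1)c1c(OCc2ccccc2)cc(OCc2ccccc2)c2c1O[C@H](c1cc(OCc3ccccc3)c(OCc3ccccc3)c(OCc3ccccc3)c1)[C@H](OCc1ccccc1)C2 | intermediate
29 | vinylketene O=C=C(CH=CH2)–CH(HBE)–CH2–CH(OC≡CH)(DBP), stereocentres as in 28 | C=CC(=C=O)[C@@H](C[C@H](OC#C)c1ccc(OCc2ccccc2)c(OCc2ccccc2)c1)c1c(OCc2ccccc2)cc(OCc2ccccc2)c2c1O[C@H](c1cc(OCc3ccccc3)c(OCc3ccccc3)c(OCc3ccccc3)c1)[C@H](OCc1ccccc1)C2 | intermediate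
30 | 3-(DBP)-5-(HBE)-6-vinyl-2-oxabicyclo[4.2.0]oct-1(8)-en-7-one, C3 and C5 as upper C2 and C4 of 33, C6 either way | C=CC14C(=O)C=C1O[C@H](c1ccc(OCc2ccccc2)c(OCc2ccccc2)c1)C[C@H]4c1c(OCc2ccccc2)cc(OCc2ccccc2)c2c1O[C@H](c1cc(OCc3ccccc3)c(OCc3ccccc3)c(OCc3ccccc3)c1)[C@H](OCc1ccccc1)C2 | intermediate
31 | 2-[2-(DBP)-4-(HBE)-5-vinyl-3,4-dihydro-2H-pyran-6-yl]ethenone, C2 and C4 as in 33 | C=CC4=C(C=C=O)O[C@H](c1ccc(OCc2ccccc2)c(OCc2ccccc2)c1)C[C@H]4c1c(OCc2ccccc2)cc(OCc2ccccc2)c2c1O[C@H](c1cc(OCc3ccccc3)c(OCc3ccccc3)c(OCc3ccccc3)c1)[C@H](OCc1ccccc1)C2 | intermediate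
32 | 2-(DBP)-4-(HBE)-3,4-dihydro-2H-chromen-7(6H)-one, C2 and C4 as in 33 | O=C1CC=C4C(=C1)O[C@H](c1ccc(OCc2ccccc2)c(OCc2ccccc2)c1)C[C@H]4c1c(OCc2ccccc2)cc(OCc2ccccc2)c2c1O[C@H](c1cc(OCc3ccccc3)c(OCc3ccccc3)c(OCc3ccccc3)c1)[C@H](OCc1ccccc1)C2 | intermediate
33 | (2S,4R)-2-(DBP)-4-(HBE)chroman-7-ol | Oc1ccc2c(c1)O[C@H](c1ccc(OCc3ccccc3)c(OCc3ccccc3)c1)C[C@H]2c1c(OCc2ccccc2)cc(OCc2ccccc2)c2c1O[C@H](c1cc(OCc3ccccc3)c(OCc3ccccc3)c(OCc3ccccc3)c1)[C@H](OCc1ccccc1)C2 | intermediate
34 | (2R,3R)-8-[(2S,4R)-2-(3,4-dihydroxyphenyl)-7-hydroxychroman-4-yl]-2-(3,4,5-trihydroxyphenyl)chromane-3,5,7-triol | Oc1ccc2c(c1)O[C@H](c1ccc(O)c(O)c1)C[C@H]2c1c(O)cc(O)c2c1O[C@H](c1cc(O)c(O)c(O)c1)[C@H](O)C2 | target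

## Step count and least certain steps

Total step count: 20. Longest linear sequence: 20 steps (1 → 34); 6, 17 and 22 are commercial and enter directly.

**Step 19 (key step, new method).**
- What may go wrong: a 1,2-hydride shift from C4 to the carbene carbon can compete with the Wolff migration, because a fully substituted acyclic diazo ketone populates the conformer that rearranges in concert less well. The benzylic ynol ether can be lost thermally before the cycloaddition. The carbene can also be intercepted by a neighbouring benzyl ether oxygen.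
- Fallback (known chemistry, sets out from 3, returns at 34): the upper unit is attached by acid-mediated flavan-4-yl coupling. Racemic 7-(benzyloxy)-2-(DBP)chroman-4-one F1 is made by Claisen–Schmidt condensation of 1-[4-(benzyloxy)-2-hydroxyphenyl]ethanone with 3,4-bis(benzyloxy)benzaldehyde and ring closure. It is resolved by asymmetric transfer hydrogenation (RuCl(TsDPEN)(p-cymene) of the handedness that reduces the 2S ketone, HCO2H/Et3N) to the cis-(2S,4S)-flavan-4-ol F2. Ionisation of F2 with BF3·OEt2 in CH2Cl2 at −78 → −30 °C in the presence of excess 3 should give, by Friedel–Crafts attack of lower C8 anti to the 2-aryl group, the 2,4-trans nona-O-benzyl dimer F3. Hydrogenolysis as in step 20 then gives 34.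

**Step 18 (diazo transfer).**
- What may go wrong: conjugate addition of the cross-conjugated enolate to vinyl ketone not yet deprotonated (oligomerisation), metalation and acylation at the acetylenic C–H, and bimolecular dipolar cycloaddition of the diazo group to the acryloyl unit on standing.
- Fallback (sets out from 14, returns at 33): the vinyl group is capped with a removable silyl group. (E)-2-(Trimethylsilyl)vinylmagnesium bromide replaces the vinyl Grignard reagent of step 11 and the reactions of steps 11–18 are repeated. This gives in turn the silylvinyl lactone F4, the hydroxy ketone F5, the triethylsilyl ether F6, the (S)-carbinol F7, the ynol ether F8, the allylic alcohol F9, the β-silyl enone F10 (shielded against conjugate addition) and the diazo ketone F11. Irradiation and warming as in step 19 should give the 6-(trimethylsilyl)phenol F12, and ipso-protodesilylation (CF3CO2H, CH2Cl2, 0 °C) leads to 33.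

**Step 15 (ynol ether).**
- What may go wrong: incomplete capture of dichloroacetylene by the hindered secondary benzylic alkoxide, migration of the silyl group to the alkoxide, or hydration of the product during isolation.
- Fallback (sets out from 21, returns at 24): formylation (formic acetic anhydride, pyridine, 0 °C) gives the formate F13. Ramirez-type dibromo-olefination of the formate carbonyl (CBr4, PPh3, CH2Cl2) gives the 2,2-dibromovinyl ether F14. n-BuLi (2.2 equiv, −78 °C) converts F14 into the lithium alkynyl ether, and a methanol quench gives 24. No potassium alkoxide and no dichloroacetylene are involved.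

**Step 9 (desymmetrisation).**
- What may go wrong: poor differentiation of the two carbonyl groups, if the bulky chiral aryl group next to the reacting ring overrides or opposes the catalyst.
- Fallback (sets out from 11, returns at 16): the anhydride is opened with stoichiometric (S)-1-(naphthalen-1-yl)ethanol (or its enantiomer, chosen by the same test as the catalyst) and DMAP in CH2Cl2 at −40 °C to give the 1-(naphthalen-1-yl)ethyl hemiester F15. Here the controlling element sits on the nucleophile, and the diastereomeric hemiesters should be separable. F15 is taken through the chemistry of step 10 to the aldehyde F16. Vinyl addition and lactonisation, which releases the naphthylethanol, return to 16.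

**Step 5 (Knoevenagel–Michael).**
- What may go wrong: slow conjugate addition to the hindered, electron-rich arylidenemalonate and reversal of the addition (retro-Michael) during work-up.
- Fallback (sets out from 4, returns at 10): 4 is lithiated (n-BuLi, −78 °C), transmetalated with ZnCl2 and cross-coupled (Negishi, Pd2(dba)3/SPhos) with dimethyl 3-(trifluoromethylsulfonyloxy)pent-2-enedioate to give the dimethyl 3-arylpent-2-enedioate F17. Conjugate reduction with Mg in MeOH gives dimethyl 3-(HBE)pentanedioate F18, and saponification as in step 7 returns to 10.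

## Further compounds

F1 | step 19 | racemic 7-(benzyloxy)-2-[3,4-bis(benzyloxy)phenyl]chroman-4-one | O=C1CC(c2ccc(OCc3ccccc3)c(OCc3ccccc3)c2)Oc2cc(OCc3ccccc3)ccc12
F2 | step 19 | (2S,4S)-7-(benzyloxy)-2-[3,4-bis(benzyloxy)phenyl]chroman-4-ol | c1ccccc1COc1ccc2c(c1)O[C@H](c1ccc(OCc3ccccc3)c(OCc3ccccc3)c1)C[C@@H]2O
F3 | step 19 | nona-O-benzyl ether of 34 | c1ccccc1COc1ccc2c(c1)O[C@H](c1ccc(OCc3ccccc3)c(OCc3ccccc3)c1)C[C@H]2c1c(OCc2ccccc2)cc(OCc2ccccc2)c2c1O[C@H](c1cc(OCc3ccccc3)c(OCc3ccccc3)c(OCc3ccccc3)c1)[C@H](OCc1ccccc1)C2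
F4 | step 18 | (4S)-4-(HBE)-6-[(E)-2-(trimethylsilyl)vinyl]oxan-2-one (both C6 epimers) | C[Si](C)(C)/C=C/C1C[C@@H](CC(=O)O1)c1c(OCc2ccccc2)cc(OCc2ccccc2)c2c1O[C@H](c1cc(OCc3ccccc3)c(OCc3ccccc3)c(OCc3ccccc3)c1)[C@H](OCc1ccccc1)C2
F5 | step 18 | 7-(trimethylsilyl) analogue of 19 | C[Si](C)(C)/C=C/C(O)C[C@@H](CC(=O)c1ccc(OCc2ccccc2)c(OCc2ccccc2)c1)c1c(OCc2ccccc2)cc(OCc2ccccc2)c2c1O[C@H](c1cc(OCc3ccccc3)c(OCc3ccccc3)c(OCc3ccccc3)c1)[C@H](OCc1ccccc1)C2
F6 | step 18 | 7-(trimethylsilyl) analogue of 20 | C[Si](C)(C)/C=C/C(O[Si](CC)(CC)CC)C[C@@H](CC(=O)c1ccc(OCc2ccccc2)c(OCc2ccccc2)c1)c1c(OCc2ccccc2)cc(OCc2ccccc2)c2c1O[C@H](c1cc(OCc3ccccc3)c(OCc3ccccc3)c(OCc3ccccc3)c1)[C@H](OCc1ccccc1)C2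
F7 | step 18 | 7-(trimethylsilyl) analogue of 21 | C[Si](C)(C)/C=C/C(O[Si](CC)(CC)CC)C[C@@H](C[C@H](O)c1ccc(OCc2ccccc2)c(OCc2ccccc2)c1)c1c(OCc2ccccc2)cc(OCc2ccccc2)c2c1O[C@H](c1cc(OCc3ccccc3)c(OCc3ccccc3)c(OCc3ccccc3)c1)[C@H](OCc1ccccc1)C2
F8 | step 18 | 1-(trimethylsilyl) analogue of 24 | C[Si](C)(C)/C=C/C(O[Si](CC)(CC)CC)C[C@@H](C[C@H](OC#C)c1ccc(OCc2ccccc2)c(OCc2ccccc2)c1)c1c(OCc2ccccc2)cc(OCc2ccccc2)c2c1O[C@H](c1cc(OCc3ccccc3)c(OCc3ccccc3)c(OCc3ccccc3)c1)[C@H](OCc1ccccc1)C2
F9 | step 18 | 1-(trimethylsilyl) analogue of 25 | C[Si](C)(C)/C=C/C(O)C[C@@H](C[C@H](OC#C)c1ccc(OCc2ccccc2)c(OCc2ccccc2)c1)c1c(OCc2ccccc2)cc(OCc2ccccc2)c2c1O[C@H](c1cc(OCc3ccccc3)c(OCc3ccccc3)c(OCc3ccccc3)c1)[C@H](OCc1ccccc1)C2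
F10 | step 18 | (E)-1-(trimethylsilyl) analogue of 26 | C[Si](C)(C)/C=C/C(=O)C[C@@H](C[C@H](OC#C)c1ccc(OCc2ccccc2)c(OCc2ccccc2)c1)c1c(OCc2ccccc2)cc(OCc2ccccc2)c2c1O[C@H](c1cc(OCc3ccccc3)c(OCc3ccccc3)c(OCc3ccccc3)c1)[C@H](OCc1ccccc1)C2
F11 | step 18 | (E)-1-(trimethylsilyl) analogue of 28 | C[Si](C)(C)/C=C/C(=O)C(=[N+]=[N-])[C@@H](C[C@H](OC#C)c1ccc(OCc2ccccc2)c(OCc2ccccc2)c1)c1c(OCc2ccccc2)cc(OCc2ccccc2)c2c1O[C@H](c1cc(OCc3ccccc3)c(OCc3ccccc3)c(OCc3ccccc3)c1)[C@H](OCc1ccccc1)C2
F12 | step 18 | (2S,4R)-2-(DBP)-4-(HBE)-6-(trimethylsilyl)chroman-7-ol | Oc1c([Si](C)(C)C)cc2c(c1)O[C@H](c1ccc(OCc3ccccc3)c(OCc3ccccc3)c1)C[C@H]2c1c(OCc2ccccc2)cc(OCc2ccccc2)c2c1O[C@H](c1cc(OCc3ccccc3)c(OCc3ccccc3)c(OCc3ccccc3)c1)[C@H](OCc1ccccc1)C2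
F13 | step 15 | formate ester of 21 | C=CC(O[Si](CC)(CC)CC)C[C@@H](C[C@H](OC=O)c1ccc(OCc2ccccc2)c(OCc2ccccc2)c1)c1c(OCc2ccccc2)cc(OCc2ccccc2)c2c1O[C@H](c1cc(OCc3ccccc3)c(OCc3ccccc3)c(OCc3ccccc3)c1)[C@H](OCc1ccccc1)C2
F14 | step 15 | 2,2-dibromovinyl ether of 21 | C=CC(O[Si](CC)(CC)CC)C[C@@H](C[C@H](OC=C(Br)Br)c1ccc(OCc2ccccc2)c(OCc2ccccc2)c1)c1c(OCc2ccccc2)cc(OCc2ccccc2)c2c1O[C@H](c1cc(OCc3ccccc3)c(OCc3ccccc3)c(OCc3ccccc3)c1)[C@H](OCc1ccccc1)C2
F15 | step 9 | (3S)-5-[(S)-1-(naphthalen-1-yl)ethoxy]-5-oxo-3-(HBE)pentanoic acid | C[C@@H](c1cccc2ccccc12)OC(=O)C[C@H](CC(=O)O)c1c(OCc2ccccc2)cc(OCc2ccccc2)c2c1O[C@H](c1cc(OCc3ccccc3)c(OCc3ccccc3)c(OCc3ccccc3)c1)[C@H](OCc1ccccc1)C2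
F16 | step 9 | (S)-1-(naphthalen-1-yl)ethyl (3S)-5-oxo-3-(HBE)pentanoate | C[C@@H](c1cccc2ccccc12)OC(=O)C[C@H](CC=O)c1c(OCc2ccccc2)cc(OCc2ccccc2)c2c1O[C@H](c1cc(OCc3ccccc3)c(OCc3ccccc3)c(OCc3ccccc3)c1)[C@H](OCc1ccccc1)C2
F17 | step 5 | dimethyl 3-(HBE)pent-2-enedioate | COC(=O)CC(=CC(=O)OC)c1c(OCc2ccccc2)cc(OCc2ccccc2)c2c1O[C@H](c1cc(OCc3ccccc3)c(OCc3ccccc3)c(OCc3ccccc3)c1)[C@H](OCc1ccccc1)C2
F18 | step 5 | dimethyl 3-(HBE)pentanedioate | COC(=O)CC(CC(=O)OC)c1c(OCc2ccccc2)cc(OCc2ccccc2)c2c1O[C@H](c1cc(OCc3ccccc3)c(OCc3ccccc3)c(OCc3ccccc3)c1)[C@H](OCc1ccccc1)C2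
A1 | alternative 1 | flavan-4-yl phenol with lower C7 hydroxyl, C8a triisopropylsilyl ether, C5 benzyl ether and C4a cinnamyl group | c1ccccc1COc1ccc2c(c1)O[C@H](c1ccc(OCc3ccccc3)c(OCc3ccccc3)c1)C[C@H]2c1c(O)cc(OCc2ccccc2)c(C/C=C/c2cc(OCc3ccccc3)c(OCc3ccccc3)c(OCc3ccccc3)c2)c1O[Si](C(C)C)(C(C)C)C(C)C
A2 | alternative 1 | 3-(benzyloxy)-2-[(E)-3-[3,4,5-tris(benzyloxy)phenyl]allyl]cyclobut-2-en-1-one | O=C1CC(OCc2ccccc2)=C1C/C=C/c1cc(OCc2ccccc2)c(OCc2ccccc2)c(OCc2ccccc2)c1
A3 | alternative 1 | 7-(benzyloxy)-2-(DBP)-4-[(triisopropylsilyloxy)ethynyl]chromane, configured at C2 and C4 as in 33 | c1ccccc1COc1ccc2c(c1)O[C@H](c1ccc(OCc3ccccc3)c(OCc3ccccc3)c1)C[C@H]2C#CO[Si](C(C)C)(C(C)C)C(C)C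
A4 | alternative 2 | nona-O-benzyl ether of 34 | c1ccccc1COc1ccc2c(c1)O[C@H](c1ccc(OCc3ccccc3)c(OCc3ccccc3)c1)C[C@H]2c1c(OCc2ccccc2)cc(OCc2ccccc2)c2c1O[C@H](c1cc(OCc3ccccc3)c(OCc3ccccc3)c(OCc3ccccc3)c1)[C@H](OCc1ccccc1)C2
A5 | alternative 2 | (1R)-1-(DBP)-3-[4-(benzyloxy)-2-hydroxyphenyl]-3-(HBE)propan-1-ol, C3 as upper C4 of 34 | c1ccccc1COc1ccc(c(O)c1)[C@@H](C[C@@H](O)c1ccc(OCc3ccccc3)c(OCc3ccccc3)c1)c1c(OCc2ccccc2)cc(OCc2ccccc2)c2c1O[C@H](c1cc(OCc3ccccc3)c(OCc3ccccc3)c(OCc3ccccc3)c1)[C@H](OCc1ccccc1)C2
A6 | alternative 3 | 8-(flavan-4-yl)-2-aryl-2H-chromene-3-carbaldehyde with lower C2 as in 34 | c1ccccc1COc1ccc2c(c1)O[C@H](c1ccc(OCc3ccccc3)c(OCc3ccccc3)c1)C[C@H]2c1c(OCc2ccccc2)cc(OCc2ccccc2)c2c1O[C@H](c1cc(OCc3ccccc3)c(OCc3ccccc3)c(OCc3ccccc3)c1)C(C=O)=C2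
A7 | alternative 3 | 4,6-bis(benzyloxy)-3-[(2S,4R)-7-(benzyloxy)-2-(DBP)chroman-4-yl]-2-hydroxybenzaldehyde | c1ccccc1COc1ccc2c(c1)O[C@H](c1ccc(OCc3ccccc3)c(OCc3ccccc3)c1)C[C@H]2c1c(OCc2ccccc2)cc(OCc2ccccc2)c(C=O)c1O
A8 | alternative 3 | (E)-3-[3,4,5-tris(benzyloxy)phenyl]prop-2-enal | O=C/C=C/c1cc(OCc2ccccc2)c(OCc2ccccc2)c(OCc2ccccc2)c1
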